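**Strategy.** The 20-membered ring is cut at two bonds on ring B: the aryl–alkyl bond B6–C1 and the diaryl ether bond O–B1 (ring B: B1 ether carbon, B2 and B4 hydroxylated, B6 chain-bearing). The key step exploits that B1 and B6 are adjacent and that B6 is the only C–H flanking B1. A palladium/norbornene relay alkylates B6 and then etherifies B1 with the same bifunctional partner, closing the macrocycle in one operation. Its precursors are commercial 1-iodo-2,4-dimethoxybenzene and a ring A phenol, 3-(14-iodotetradecyl)-5-methoxyphenol, carrying the primary iodide at the end of the C14 chain. Global demethylation then gives the target.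

Key step: step 5

Remark: the target is achiral, so no stereochemical control is needed; the diene, the aryl bromide, the aryl iodide and norbornene are taken as purchased.

**Step 1**
Reactants: 1 tetradeca-1,13-diene; 2 1-bromo-3,5-dimethoxybenzene
Product: 4 1,3-dimethoxy-5-(tetradec-13-en-1-yl)benzene, via B-(tetradec-13-enyl)-9-BBN 3 (not isolated)
Conditions: 1 (3.5 equiv), 9-BBN (1.2 equiv, 0.5 M in THF), 0 °C to rt; then 2 (1.0 equiv), Pd(dppf)Cl2 (3 mol %), 3 M aq NaOH, THF, 65 °C; excess 1 recovered
Reagents that add atoms: none
Why: 9-BBN adds anti-Markovnikov to one terminal alkene (the excess of diene keeps double addition low) and the primary B-alkyl borane then undergoes B-alkyl Suzuki–Miyaura coupling with the aryl bromide, the wide-bite-angle dppf ligand disfavouring β-hydride elimination.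

**Step 2**
Reactants: 4 1,3-dimethoxy-5-(tetradec-13-en-1-yl)benzene
Product: 6 14-(3,5-dimethoxyphenyl)tetradecan-1-ol, via B-[14-(3,5-dimethoxyphenyl)tetradecyl]-9-BBN 5 (not isolated)
Conditions: 9-BBN (1.3 equiv), THF, 0 °C to rt; then 3 M aq NaOH, 30% H2O2, 0 °C to rt
Reagents that add atoms: hydrogen peroxide, OO
Why: Hydroboration–oxidation places boron on the terminal carbon and alkaline peroxide replaces it by hydroxyl, while the arene and its ethers are inert.

**Step 3**
Reactants: 6 14-(3,5-dimethoxyphenyl)tetradecan-1-ol
Product: 7 3-(14-hydroxytetradecyl)-5-methoxyphenol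
Conditions: NaSEt (3 equiv), DMF, 140 °C; then 1 M HCl
Reagents that add atoms: none
Why: SN2 demethylation of an aryl methyl ether by ethanethiolate should stop after one methyl group because the phenoxide formed makes the second aryloxide a far poorer leaving group, and the aliphatic alcohol is not affected.

**Step 4**
Reactants: 7 3-(14-hydroxytetradecyl)-5-methoxyphenol
Product: 8 3-(14-iodotetradecyl)-5-methoxyphenol
Conditions: PPh3 (1.3 equiv) and I2 (1.25 equiv) premixed, imidazole (1.5 equiv), CH2Cl2, 0 °C, dark; product kept cold and used promptly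
Reagents that add atoms: iodine, II
Why: Appel iodination converts the primary alcohol to an alkoxyphosphonium ion that iodide displaces by SN2, whereas a phenoxyphosphonium ion cannot be displaced at an sp2 carbon and reverts on aqueous work-up, and premixing PPh3 with I2 leaves no free iodine to attack ring A.

**Step 5**
Reactants: 8 3-(14-iodotetradecyl)-5-methoxyphenol; 9 1-iodo-2,4-dimethoxybenzene; 10 norbornene (2 equiv, mediator, not incorporated)
Product: 11 macrocycle trimethyl ether, 1⁵,3⁴,3⁶-trimethoxy-2-oxa-1(1,3),3(1,2)-dibenzenacycloheptadecaphane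
Conditions: Pd(OAc)2 (10 mol %), tBuXPhos (2-di-tert-butylphosphino-2′,4′,6′-triisopropylbiphenyl, 20 mol %), K3PO4 (4 equiv, milled), toluene, 100 °C, closed vessel; 8 and 9 (1:1.1) co-added by syringe pump over 12 h to about 5 mM
Reagents that add atoms: none
Why: Proposed new method: oxidative addition of zerovalent palladium into the B1–I bond of 9, syn insertion of norbornene and base-assisted palladation of the lone ortho C–H at B6 should give the five-membered aryl–norbornyl palladacycle, to which the primary iodide of 8 adds (tetravalent palladium) before C(sp2)–C(sp3) reductive elimination forms B6–C1. With B1 now flanked by the B2 methoxy group and the new chain, β-carbon elimination releases norbornene and leaves a divalent arylpalladium at B1, which binds the tethered ring A phenoxide and forms O–B1 by C–O reductive elimination, a step favoured by the bulky di-tert-butyl biaryl phosphine and by the di-ortho substitution. The closest known reaction type is the Catellani ortho alkylation with ipso C–O termination by an alkoxide derived from an epoxide partner (dihydrobenzofuran annulation), taken together with palladium-catalysed diaryl ether formation from phenols under the same ligand and base class. The 20-membered ring is closed in the termination event, an intramolecular aryl–oxygen reductive elimination from a macrocyclic arylpalladium phenoxide under pseudo-high dilution, and no stereocentre is formed. Regioselectivity is fixed because B6 is the only C–H ortho to iodine and a second alkylation is impossible because B2 is substituted; the chemoselectivity needed (palladacycle alkylation ahead of phenoxide O-alkylation or direct O-arylation) rests on the insoluble weak base in toluene, fast norbornene insertion and the low standing concentration of 8.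

**Step 6**
Reactants: 11 macrocycle trimethyl ether
Product: 12 2-oxa-1(1,3),3(1,2)-dibenzenacycloheptadecaphane-1⁵,3⁴,3⁶-triol (CNP0173380.0)
Conditions: BBr3 (6 equiv), CH2Cl2, −78 °C to rt; then H2O, 0 °C
Reagents that add atoms: none
Why: BBr3 cleaves aryl methyl ethers by O–B coordination and bromide attack on the methyl carbon, while the diaryl ether has no sp3 carbon on oxygen and the saturated tether has no reactive site, so only the three methoxy groups should react.

**Compound list**
1 | tetradeca-1,13-diene | C=CCCCCCCCCCCCC=C | starting material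
2 | 1-bromo-3,5-dimethoxybenzene | COc1cc(Br)cc(OC)c1 | starting material
3 | 9-(tetradec-13-en-1-yl)-9-borabicyclo[3.3.1]nonane | C=CCCCCCCCCCCCCB1C2CCCC1CCC2 | intermediate (not isolated)
4 | 1,3-dimethoxy-5-(tetradec-13-en-1-yl)benzene | COc1cc(OC)cc(CCCCCCCCCCCCC=C)c1 | intermediate
5 | 9-[14-(3,5-dimethoxyphenyl)tetradecyl]-9-borabicyclo[3.3.1]nonane | COc1cc(OC)cc(CCCCCCCCCCCCCCB2C3CCCC2CCC3)c1 | intermediate (not isolated)
6 | 14-(3,5-dimethoxyphenyl)tetradecan-1-ol | COc1cc(OC)cc(CCCCCCCCCCCCCCO)c1 | intermediate
7 | 3-(14-hydroxytetradecyl)-5-methoxyphenol | COc1cc(O)cc(CCCCCCCCCCCCCCO)c1 | intermediate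
8 | 3-(14-iodotetradecyl)-5-methoxyphenol | COc1cc(O)cc(CCCCCCCCCCCCCCI)c1 | intermediate (key-step precursor)
9 | 1-iodo-2,4-dimethoxybenzene | COc1ccc(I)c(OC)c1 | starting material (key-step precursor)
10 | norbornene (bicyclo[2.2.1]hept-2-ene) | C1=CC2CCC1C2 | starting material (mediator, not incorporated)
11 | 1⁵,3⁴,3⁶-trimethoxy-2-oxa-1(1,3),3(1,2)-dibenzenacycloheptadecaphane (ring A: 5-methoxy-1,3-phenylene; ring B: O on B1, OMe on B2 and B4, chain on B6; fourteen CH2 groups join B6 to ring A) | COc1cc2cc(c1)Oc1c(OC)cc(OC)cc1CCCCCCCCCCCCCC2 | intermediate (key-step product)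
12 | 2-oxa-1(1,3),3(1,2)-dibenzenacycloheptadecaphane-1⁵,3⁴,3⁶-triol | Oc1cc2cc(c1)Oc1c(O)cc(O)cc1CCCCCCCCCCCCCC2 | target

**Total step count:** 6. **Longest linear sequence:** 6 steps (1 and 2 to 12); 9 and 10 are bought.

**Steps most likely to fail**

1. Step 5. The phenoxide may be O-alkylated by the primary iodide (oligomeric alkyl aryl ethers). The aryl iodide may be O-arylated directly without the norbornene relay. The final C–O reductive elimination may lose out to ipso reduction or to intermolecular etherification. Fallback by known chemistry, setting out from 4 and returning at 11: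
   - NaSEt in DMF at 140 °C should give 3-methoxy-5-(tetradec-13-en-1-yl)phenol F1.
   - Ullmann etherification of F1 with purchased 2-bromo-3,5-dimethoxybenzaldehyde (COc1cc(C=O)c(Br)c(OC)c1; CuI, N,N-dimethylglycine, Cs2CO3, dioxane, 100 °C), the ortho formyl group activating the hindered bromide, should give 3,5-dimethoxy-2-[3-methoxy-5-(tetradec-13-en-1-yl)phenoxy]benzaldehyde F2.
   - Wittig methylenation (Ph3PCH3Br, KOtBu, THF, 0 °C) should give 1-ethenyl-3,5-dimethoxy-2-[3-methoxy-5-(tetradec-13-en-1-yl)phenoxy]benzene F3.
   - Ring-closing metathesis (second-generation Grubbs catalyst, CH2Cl2, 2 mM, 40 °C) should close the 20-membered ring as 1⁵,3⁴,3⁶-trimethoxy-2-oxa-1(1,3),3(1,2)-dibenzenacycloheptadecaphan-4-ene F4 (E/Z mixture).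
   - Hydrogenation (H2, Pd/C, EtOAc) then gives 11.

2. Step 4. Electrophilic iodination of the activated ring A may compete, or the iodoalkyl phenol may alkylate itself during isolation. Fallback, setting out from 7 and returning at 8: Appel bromination (CBr4, PPh3, CH2Cl2, 0 °C) should give 3-(14-bromotetradecyl)-5-methoxyphenol F5, and Finkelstein exchange (NaI, acetone, reflux) under neutral conditions then gives 8. No electrophilic iodine meets the ring on this path.

3. Step 1. Double hydroboration of the symmetric diene would give a bis-arylated chain, and protodeboronation or β-hydride elimination may erode the alkyl coupling. Fallback, setting out from 2 and returning at 6 (steps 1 and 2 are both replaced):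
   - Purchased 12-bromododecan-1-ol (OCCCCCCCCCCCCBr) and LiC≡CH·ethylenediamine (3 equiv, DMSO, rt) should give tetradec-13-yn-1-ol F6.
   - Sonogashira coupling of 2 with F6 (Pd(PPh3)2Cl2, CuI, Et3N, 80 °C) should give 14-(3,5-dimethoxyphenyl)tetradec-13-yn-1-ol F7.
   - Hydrogenation (H2, Pd/C, EtOAc) then gives 6.

**Further compounds**
F1 | step 5 | 3-methoxy-5-(tetradec-13-en-1-yl)phenol | COc1cc(O)cc(CCCCCCCCCCCCC=C)c1
F2 | step 5 | 3,5-dimethoxy-2-[3-methoxy-5-(tetradec-13-en-1-yl)phenoxy]benzaldehyde | COc1cc(C=O)c(Oc2cc(OC)cc(CCCCCCCCCCCCC=C)c2)c(OC)c1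
F3 | step 5 | 1-ethenyl-3,5-dimethoxy-2-[3-methoxy-5-(tetradec-13-en-1-yl)phenoxy]benzene | COc1cc(C=C)c(Oc2cc(OC)cc(CCCCCCCCCCCCC=C)c2)c(OC)c1
F4 | step 5 | 1⁵,3⁴,3⁶-trimethoxy-2-oxa-1(1,3),3(1,2)-dibenzenacycloheptadecaphan-4-ene (E/Z mixture) | COc1cc2cc(c1)Oc1c(OC)cc(OC)cc1C=CCCCCCCCCCCCC2
F5 | step 4 | 3-(14-bromotetradecyl)-5-methoxyphenol | COc1cc(O)cc(CCCCCCCCCCCCCCBr)c1
F6 | step 1 | tetradec-13-yn-1-ol | C#CCCCCCCCCCCCCO
F7 | step 1 | 14-(3,5-dimethoxyphenyl)tetradec-13-yn-1-ol | COc1cc(OC)cc(C#CCCCCCCCCCCCCO)c1
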